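The numbers of this flask are invented, and the outcome is calculated.

A small charge of substrate, 20 mM, meets activator, 22.0 mM, and you want as much of that substrate as possible closed to ring. Here are the four set-ups, the steps and the questions.

| flask | substrate | activator | time | remark |
|---|---|---|---|---|
| theta | 20 mM | 22.0 mM | 15 s | everything together in a closed stirred flask, run for 15 s |
| delta | 20 mM | 22.0 mM |  | one stirred flow tank at steady state, fed with the mixture as stated, mean residence time 150 s |
| gamma | 20 mM (fed, over 12.0 s) | 22.0 mM | 15 s | a stirred flask in which substrate is dosed at a steady rate over 12.0 s without added volume, worked up at 15 s |
| eta | 20 mM | 22.0 mM |  | one stirred flow tank at steady state, fed with the mixture as stated, mean residence time 15 s |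

    substrate + activator → activated form (k1 = 8.1 L mol⁻¹ s⁻¹)
    activated form → ring (k2 = 0.78 s⁻¹)
    substrate + activated form → open dimer (k3 = 240 L mol⁻¹ s⁻¹)
    2 activator → homo dimer (k4 = 1.2 L mol⁻¹ s⁻¹)

- in percentages every species weighs as the substrate in it: one open dimer counts as two
- two of one species on the left: rate k times its square, two consumed each time
- the stated concentrations are those of everything mixed, before any reaction; amounts are the same in each set-up
- the feed brings no volume worth counting
- run time (theta): 15 s

* the set-up with the highest amount of ring at the outlet or at the end, in percent of the substrate put in ("none" if the first two lie within 2 percentage points) (theta / delta / gamma / eta / none)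
* amount of ring at the outlet or at the end, in percent of the substrate put in, theta
* amount of ring at the outlet or at the end, in percent of the substrate put in, delta
* amount of ring at the outlet or at the end, in percent of the substrate put in, gamma
* amount of ring at the outlet or at the end, in percent of the substrate put in, eta

Each activated form has two exits: it closes, or free substrate captures it. Carry one quantity, the crossover fraction, which is the fraction of the substrate charge, still free, at which closing and capture run equally fast: k2 over k3 times the charge, 16.2 %. At a free fraction a, the ring share (the selectivity) is crossover/(crossover + a). An activated form costs one substrate, and a second if captured, so the cost per activated form is two minus the share.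

Set delta beside its neighbour eta: the same tank and the same feed, with delta's residence time ten times eta's. In a tank the free fraction has one value, so my reckoning is short. Counting the step to homo dimer as the one loss of activator, the tank keeps 29.8 % of the activator in delta and 65.8 % in eta. Replace the varying cost by its mean, 1.50. The substrate balance then gives a free fraction of 7.73 % in delta and 27.5 % in eta. So delta stands below the crossover and eta above it, with ring shares of 0.678 and 0.371. The costs come out at 1.32 and 1.63, so the mean errs by 13.5 % and 7.92 %. With those costs, ring comes to 47.3 % of the charge in delta and 16.5 % in eta. I did not count the activator that activation spends, so I take both figures as leaning high.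

The forecast names delta, with 14.1 % for theta, 34.3 % for delta, 14 % for gamma and 13 % for eta. For delta that is less than my figure. Its ground: “ring yield depends on keeping free substrate low”.

The flask gives delta as best, with 34.3 % of ring against 14.3 % in theta, 14.0 % in gamma and 13.1 % in eta. In delta, substrate stood at 12.5 % of the charge, below the crossover, which puts the ring share at 0.564. In eta, ring set against open dimer, each open dimer holding two substrates, gives a ring share of 0.331, and at that share the crossover puts free substrate at 32.9 % of the charge, above the crossover.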